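The six-membered carbocycle is cut at C6–C1 and C4–C5 (ring carbons run from the gem-dimethyl carbon C1 to the chain-bearing epoxide carbon C6; C7 is the first chain carbon). One Lewis-acid-mediated Michael–aldol annulation joins two commercial acyclic carbonyl compounds: mesityl oxide supplies C1–C4, the two methyls on C1 and the oxygen on C3; methyl acetoacetate supplies C5, its methyl, C6 and C7. The step exploits the 1,5-dicarbonyl relationship between C3 and C5 across the quaternary C1 and delivers the whole carbocycle with every carbon substituent in place. Later steps set C3 by oxazaborolidine reduction and the anti C5–C6 epoxide by tartrate-controlled epoxidation.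

Key step: step 1

Remark: C1–C7 in the text are the locants defined above; systematic names carry their own locants.
Remark: the sense of induction in step 2 is assigned on the usual model in which the alkenyl arm of a cyclic enone acts as the larger ketone substituent.

Step 1
Reactants: 1 mesityl oxide; 2 methyl acetoacetate
Product: 5 methyl 2,6,6-trimethyl-4-oxocyclohex-2-ene-1-carboxylate (racemic), via diketo ester 3 (not isolated), via ketol 4 (not isolated)
Conditions: ZnCl2 (0.5 equiv), toluene–heptane, reflux, Dean–Stark
Reagents that add atoms: none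
Why: The zinc-bound enol of 2 adds through its doubly activated carbon (C6) to the β-carbon (C1) of Lewis-acid-activated 1, creating the quaternary centre in diketo ester 3; the methyl ketone of the former mesityl oxide unit then enolises toward its methyl group (C4) and attacks the acetoacetate ketone (C5), and ketol 4 loses water to give the conjugated C4=C5 enone. The closest known reaction type is the Robinson-type (Hagemann ester) Michael–aldol condensation of acetoacetic esters with methyl enones under ZnCl2 or BF3·OEt2. The single ring is closed by a 6-(enolendo)-exo-trig aldol addition followed by dehydration. The only stereocentre that survives the step, the ester-bearing C6, is formed racemic and needs no control, because it becomes trigonal again in step 5 before the epoxide centres are set. Only regioselectivity is required: the acetoacetate methylene is the sole acidic Michael donor, closure of the unhindered methyl ketone enol onto the more electrophilic β-keto ester carbonyl is the normal Hagemann mode, and the alkoxide-free medium suppresses Claisen closure onto the ester while azeotropic water removal pulls the reversible Michael step forward.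

Step 2
Reactants: 5 methyl 2,6,6-trimethyl-4-oxocyclohex-2-ene-1-carboxylate
Product: 6 methyl (1RS,4S)-4-hydroxy-2,6,6-trimethylcyclohex-2-ene-1-carboxylate (both C1 epimers, each 4S)
Conditions: (R)-2-methyl-CBS-oxazaborolidine [(3aR)-1-methyl-3,3-diphenyltetrahydro-1H,3H-pyrrolo[1,2-c][1,3,2]oxazaborole] (0.2 equiv), catecholborane (1.5 equiv), toluene, −78 °C; MeOH quench, aq NaOH wash
Reagents that add atoms: none
Why: Corey–Bakshi–Shibata reduction is 1,2-selective for cyclic enones; the catalyst binds the carbonyl lone pair on the side away from the larger alkenyl arm (C4=C5) and delivers hydride to one face, so the (R)-catalyst should set the 4S carbinol (target C3) in both C1 epimers, which converge in step 5.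

Step 3
Reactants: 6 methyl (1RS,4S)-4-hydroxy-2,6,6-trimethylcyclohex-2-ene-1-carboxylate
Product: 7 methyl (1RS,4S)-4-[(tert-butyldimethylsilyl)oxy]-2,6,6-trimethylcyclohex-2-ene-1-carboxylate
Conditions: TBSCl (1.3 equiv), imidazole (2.5 equiv), DMF, rt
Reagents that add atoms: tert-butyldimethylsilyl chloride, CC(C)(C)[Si](C)(C)Cl
Why: Standard imidazole-promoted silylation of an unhindered secondary alcohol; the silyl ether survives the hydride, oxidation, epoxidation and olefination steps and keeps the C3 oxygen from opening the later epoxide.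

Step 4
Reactants: 7 methyl (1RS,4S)-4-[(tert-butyldimethylsilyl)oxy]-2,6,6-trimethylcyclohex-2-ene-1-carboxylate
Product: 8 [(1RS,4S)-4-[(tert-butyldimethylsilyl)oxy]-2,6,6-trimethylcyclohex-2-en-1-yl]methanol
Conditions: iBu2AlH (2.5 equiv), CH2Cl2, −78 → 0 °C; aq potassium sodium tartrate work-up
Reagents that add atoms: none
Why: Exhaustive aluminium hydride reduction of the ester to the primary alcohol; the silyl ether and the isolated trisubstituted alkene are inert.

Step 5
Reactants: 8 [(1RS,4S)-4-[(tert-butyldimethylsilyl)oxy]-2,6,6-trimethylcyclohex-2-en-1-yl]methanol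
Product: 10 (4R)-4-[(tert-butyldimethylsilyl)oxy]-2,6,6-trimethylcyclohex-1-ene-1-carbaldehyde, via deconjugated aldehyde 9 (not isolated)
Conditions: (COCl)2, DMSO, CH2Cl2, −78 °C; Et3N, −78 → 0 °C; then DBU (0.2 equiv), rt
Reagents that add atoms: none
Why: Swern oxidation gives the β,γ-unsaturated aldehyde 9, whose C6–H is allylic and α to the formyl group, so amine base equilibrates the alkene into the tetrasubstituted conjugated C5=C6 position (the α- to β-cyclocitral isomerisation) and erases the racemic C6 centre; the carbinol descriptor changes from S to R through CIP priorities only.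

Step 6
Reactants: 10 (4R)-4-[(tert-butyldimethylsilyl)oxy]-2,6,6-trimethylcyclohex-1-ene-1-carbaldehyde
Product: 11 [(4R)-4-[(tert-butyldimethylsilyl)oxy]-2,6,6-trimethylcyclohex-1-en-1-yl]methanol
Conditions: NaBH4, CeCl3·7H2O, MeOH, 0 °C
Reagents that add atoms: none
Why: Luche reduction attacks the hindered enal at the carbonyl carbon only and gives the primary allylic alcohol that the directed epoxidation needs.

Step 7
Reactants: 11 [(4R)-4-[(tert-butyldimethylsilyl)oxy]-2,6,6-trimethylcyclohex-1-en-1-yl]methanol
Product: 12 [(1R,4S,6R)-4-[(tert-butyldimethylsilyl)oxy]-2,2,6-trimethyl-7-oxabicyclo[4.1.0]heptan-1-yl]methanol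
Conditions: Ti(OiPr)4 (0.2 equiv), D-(−)-diethyl tartrate (0.25 equiv), t-BuOOH (2 equiv, in decane), 4 Å molecular sieves, CH2Cl2, −20 °C
Reagents that add atoms: tert-butyl hydroperoxide, CC(C)(C)OO
Why: Sharpless asymmetric epoxidation holds the allylic alkoxide and the peroxide on the titanium tartrate and delivers oxygen to one alkene face whatever the substitution; with the D-(−) tartrate this is the face opposite the C3 silyloxy group, so C5 and C6 are set together as the anti epoxide under reagent control.

Step 8
Reactants: 12 [(1R,4S,6R)-4-[(tert-butyldimethylsilyl)oxy]-2,2,6-trimethyl-7-oxabicyclo[4.1.0]heptan-1-yl]methanol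
Product: 13 (1S,4S,6R)-4-[(tert-butyldimethylsilyl)oxy]-2,2,6-trimethyl-7-oxabicyclo[4.1.0]heptane-1-carbaldehyde
Conditions: Dess–Martin periodinane (1.3 equiv), pyridine, CH2Cl2, 0 °C → rt
Reagents that add atoms: none
Why: Buffered periodinane oxidation of the primary alcohol leaves the epoxide and silyl ether intact, and the aldehyde has no α-hydrogen and cannot epimerise (the C1 descriptor changes from R to S by CIP priority only).

Step 9
Reactants: 13 (1S,4S,6R)-4-[(tert-butyldimethylsilyl)oxy]-2,2,6-trimethyl-7-oxabicyclo[4.1.0]heptane-1-carbaldehyde; 14 (acetylmethylene)triphenylphosphorane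
Product: 15 (3E)-4-[(1S,4S,6R)-4-[(tert-butyldimethylsilyl)oxy]-2,2,6-trimethyl-7-oxabicyclo[4.1.0]heptan-1-yl]but-3-en-2-one
Conditions: 14 (2.5 equiv), toluene, 100 °C
Reagents that add atoms: none
Why: Wittig olefination with a carbonyl-stabilised ylide runs under neutral conditions that spare the epoxide, the α-oxygenated non-enolisable aldehyde is electrophilic enough despite its hindered setting, and reversible oxaphosphetane formation gives the E-enone.

Step 10
Reactants: 15 (3E)-4-[(1S,4S,6R)-4-[(tert-butyldimethylsilyl)oxy]-2,2,6-trimethyl-7-oxabicyclo[4.1.0]heptan-1-yl]but-3-en-2-one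
Product: 16 (3E)-4-[(1S,4S,6R)-4-hydroxy-2,2,6-trimethyl-7-oxabicyclo[4.1.0]heptan-1-yl]but-3-en-2-one
Conditions: Bu4NF (1.5 equiv), AcOH (1.5 equiv), THF, 0 °C → rt
Reagents that add atoms: none
Why: Fluoride cleaves the Si–O bond, and acetic acid buffering keeps the medium near neutral so that the epoxide and the enone survive; C3 is not touched.

Step 11
Reactants: 16 (3E)-4-[(1S,4S,6R)-4-hydroxy-2,2,6-trimethyl-7-oxabicyclo[4.1.0]heptan-1-yl]but-3-en-2-one; 17 myristoyl chloride
Product: 18 (1R,3S,6S)-1,5,5-trimethyl-6-[(1E)-3-oxobut-1-en-1-yl]-7-oxabicyclo[4.1.0]heptan-3-yl tetradecanoate (target)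
Conditions: 17 (1.2 equiv), pyridine, 4-(dimethylamino)pyridine (0.1 equiv), CH2Cl2, 0 °C → rt
Reagents that add atoms: none
Why: Acylpyridinium-mediated esterification of the unhindered secondary alcohol proceeds with retention at C3, and the amine base traps HCl so the acid-labile epoxide is not opened.

Compound list
1 | mesityl oxide (4-methylpent-3-en-2-one) | CC(C)=CC(C)=O | starting material
2 | methyl acetoacetate (methyl 3-oxobutanoate) | CC(=O)CC(=O)OC | starting material
3 | methyl 2-acetyl-3,3-dimethyl-5-oxohexanoate (racemic) | COC(=O)C(C(C)=O)C(C)(C)CC(C)=O | intermediate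
4 | methyl 2-hydroxy-2,6,6-trimethyl-4-oxocyclohexane-1-carboxylate (racemic diastereomer mixture) | COC(=O)C1C(C)(O)CC(=O)CC1(C)C | intermediate
5 | methyl 2,6,6-trimethyl-4-oxocyclohex-2-ene-1-carboxylate (racemic) | COC(=O)C1C(C)=CC(=O)CC1(C)C | intermediate
6 | methyl (1RS,4S)-4-hydroxy-2,6,6-trimethylcyclohex-2-ene-1-carboxylate | COC(=O)C1C(C)=C[C@@H](O)CC1(C)C | intermediate
7 | methyl (1RS,4S)-4-[(tert-butyldimethylsilyl)oxy]-2,6,6-trimethylcyclohex-2-ene-1-carboxylate | COC(=O)C1C(C)=C[C@@H](O[Si](C)(C)C(C)(C)C)CC1(C)C | intermediate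
8 | [(1RS,4S)-4-[(tert-butyldimethylsilyl)oxy]-2,6,6-trimethylcyclohex-2-en-1-yl]methanol | OCC1C(C)=C[C@@H](O[Si](C)(C)C(C)(C)C)CC1(C)C | intermediate
9 | (1RS,4S)-4-[(tert-butyldimethylsilyl)oxy]-2,6,6-trimethylcyclohex-2-ene-1-carbaldehyde | O=CC1C(C)=C[C@@H](O[Si](C)(C)C(C)(C)C)CC1(C)C | intermediate
10 | (4R)-4-[(tert-butyldimethylsilyl)oxy]-2,6,6-trimethylcyclohex-1-ene-1-carbaldehyde | O=CC1=C(C)C[C@@H](O[Si](C)(C)C(C)(C)C)CC1(C)C | intermediate
11 | [(4R)-4-[(tert-butyldimethylsilyl)oxy]-2,6,6-trimethylcyclohex-1-en-1-yl]methanol | OCC1=C(C)C[C@@H](O[Si](C)(C)C(C)(C)C)CC1(C)C | intermediate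
12 | [(1R,4S,6R)-4-[(tert-butyldimethylsilyl)oxy]-2,2,6-trimethyl-7-oxabicyclo[4.1.0]heptan-1-yl]methanol | CC(C)(C)[Si](C)(C)O[C@H]1CC(C)(C)[C@]2(CO)O[C@]2(C)C1 | intermediate
13 | (1S,4S,6R)-4-[(tert-butyldimethylsilyl)oxy]-2,2,6-trimethyl-7-oxabicyclo[4.1.0]heptane-1-carbaldehyde | CC(C)(C)[Si](C)(C)O[C@H]1CC(C)(C)[C@]2(C=O)O[C@]2(C)C1 | intermediate
14 | (acetylmethylene)triphenylphosphorane [1-(triphenylphosphoranylidene)propan-2-one] | CC(=O)C=P(c1ccccc1)(c1ccccc1)c1ccccc1 | starting material
15 | (3E)-4-[(1S,4S,6R)-4-[(tert-butyldimethylsilyl)oxy]-2,2,6-trimethyl-7-oxabicyclo[4.1.0]heptan-1-yl]but-3-en-2-one | CC(C)(C)[Si](C)(C)O[C@H]1CC(C)(C)[C@]2(/C=C/C(C)=O)O[C@]2(C)C1 | intermediate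
16 | (3E)-4-[(1S,4S,6R)-4-hydroxy-2,2,6-trimethyl-7-oxabicyclo[4.1.0]heptan-1-yl]but-3-en-2-one | O[C@H]1CC(C)(C)[C@]2(/C=C/C(C)=O)O[C@]2(C)C1 | intermediate
17 | myristoyl chloride (tetradecanoyl chloride) | CCCCCCCCCCCCCC(=O)Cl | starting material
18 | (1R,3S,6S)-1,5,5-trimethyl-6-[(1E)-3-oxobut-1-en-1-yl]-7-oxabicyclo[4.1.0]heptan-3-yl tetradecanoate | CCCCCCCCCCCCCC(=O)O[C@H]1CC(C)(C)[C@]2(/C=C/C(C)=O)O[C@]2(C)C1 | target

Total steps: 11. Longest linear sequence: 11 steps (1 and 2 to 18).

Steps most likely to fail

Step 1. The Michael addition that creates the quaternary C1 is reversible and sterically demanding. Conversion may stall while mesityl oxide self-condenses or the diketo ester closes in the other aldol sense. Fallback: setting out from 2, Knoevenagel condensation with acetone (TiCl4, pyridine, THF, 0 °C) would give methyl 2-acetyl-3-methylbut-2-enoate F1. Mukaiyama–Michael addition of 2-(trimethylsilyloxy)propene to this doubly activated acceptor (TiCl4, CH2Cl2, −78 °C) would build the quaternary carbon and deliver diketo ester 3, now isolated. Separate cyclodehydration (TsOH, toluene, Dean–Stark) would bring the route back at 5.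

Step 2. Hydride delivery may lose face selectivity for the mismatched half of racemic 5, or the saturated arm may compete as the larger group, and conjugate reduction may intrude. If only the sense of induction were reversed, the antipodal catalyst would be used. Fallback: setting out from 5, an NADPH-dependent ketoreductase chosen by screening for the (S)-carbinol (glucose and glucose dehydrogenase for cofactor recycling, phosphate buffer pH 7, DMSO co-solvent, 30 °C) would reduce the ketone under enzyme control. It returns to the route at 6 and makes no new compound (F0).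

Step 7. The tetrasubstituted alkene next to the gem-dimethyl carbon may epoxidise slowly, which would erode tartrate face control, and the titanium alkoxides may open the tertiary epoxide. Fallback: setting out from 11, substrate-controlled peracid epoxidation (mCPBA, NaHCO3, CH2Cl2, 0 °C) would give 12 together with its syn diastereomer [(1S,4S,6S)-4-[(tert-butyldimethylsilyl)oxy]-2,2,6-trimethyl-7-oxabicyclo[4.1.0]heptan-1-yl]methanol F2. The two would be separated by chromatography, and 12 rejoins the route at step 8.

Further compounds
F1 | step 1 | methyl 2-acetyl-3-methylbut-2-enoate | COC(=O)C(C(C)=O)=C(C)C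
F0 | step 2 | none | none
F2 | step 7 | [(1S,4S,6S)-4-[(tert-butyldimethylsilyl)oxy]-2,2,6-trimethyl-7-oxabicyclo[4.1.0]heptan-1-yl]methanol | CC(C)(C)[Si](C)(C)O[C@H]1CC(C)(C)[C@@]2(CO)O[C@@]2(C)C1
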